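Readings and results come from a simulation for an exercise; noise was put on by code.

Molar per minute is the unit in which you should read the two earlier runs, maple and elm, and the new flask after them.

| flask | starting material | remark | time |
|---|---|---|---|
| maple | 0.52 M | run made earlier |  |
| elm | 1.2 M | run made earlier |  |
| flask | 0.77 M |  | 15 min |

| run | time / min | target / % | isomer of the product / % |
|---|---|---|---|
| maple | 1.33 | 68 | 21 |
| maple | 2.00 | 65 | 25 |
| maple | 3.00 | 58 | 28 |
| maple | 4.00 | 56 | 30 |
| maple | 6.00 | 47 | 43 |
| maple | 10.0 | 32 | 53 |
| maple | 15.0 | 10 | 71 |
| elm | 0.833 | 66 | 18 |
| elm | 2.50 | 62 | 17 |
| elm | 4.00 | 59 | 26 |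
| elm | 6.00 | 57 | 26 |
| elm | 10.0 | 51 | 30 |
| elm | 12.0 | 49 | 32 |
| elm | 15.0 | 43 | 39 |

(standard deviation of a reading: 1.5 percentage points)

- share of target in target plus isomer of the product at 0.15 s
- share of target in target plus isomer of the product at 12 s
- share of target in target plus isomer of the product at 15 min
- which of target and isomer of the product there is more of at 15 min

- what was read earlier has a scatter of 1.5 percentage points, one standard deviation
- a reading or a percentage of target counts all its forms, free or not

In percent the runs disagree: between first and last reading, target falls by 58 percentage points in maple and by 23 points in elm. So first ask what each run loses in molar terms. Multiply each fall by its charge and divide by its time, and maple gives 0.0221 M min⁻¹, elm 0.0195 M min⁻¹. These differ by a factor of 1.13, while the charges differ by 2.31. Read so, the loss looks zero order, so take the mean as the drain, 0.0208 M min⁻¹, the molar loss of target per minute as these readings give it.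

Next, what does the drain take from the flask? Over 15 min I reckon it at 40.5% of the 0.77 M charged. That is less than the 70.5% of target that the two runs give on average when their falling lines are extended back to zero time. So I expect 30.0% of target at the end.

Then, what does the isomer of the product hold? Target and isomer of the product together stand at 81.5% on average in the last readings of the two runs, so I give the isomer of the product 51.5% in the flask, and my share is 36.8%. The two short times lie before any reading, so I draw nothing for them from the drain.

The forecast gives 81%, 80% and 36%, with isomer of the product ahead, holding that both runs lose target at “nearly the same absolute rate”. Its last share lies below mine.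

The flask gives 94.2%, 80.2% and 36.2%, with isomer of the product ahead at 53.2% against 30.1% of target. The forecast is 13 points low at the earliest time and right at the other two.

    third conformer → third product (k = 2.00 s⁻¹)
    starting material ⇌ other conformer (K = 0.760, k = 2.94 s⁻¹)
    other conformer → isomer of the product (k = 0.174 s⁻¹)
    other conformer ⇌ third conformer (K = 5.80, k = 0.0233 s⁻¹)
    starting material ⇌ target (K = 8.90, k = 0.548 s⁻¹)
    crystals ⇌ target, rate k6*(cs6 - [target]) while solid is left; crystals form when [target] > cs6 (solubility = 28.0 mM, k = 0.954 s⁻¹)
    2 other conformer → self-condensation product (k = 0.314 M⁻¹ s⁻¹)

At 15.0 min the flask holds 26.5% as crystals within its 30.1% of target, and at the drain of 0.0208 M min⁻¹ I reckon those crystals worth 9.81 min of further loss. For the neighbour charged with 1.3 M, I reckon the drain at 24.0% of its charge over 15 min, which leaves 46.5% of target. The computed neighbour holds 43.6% of target at that time, a share of 53.8%, with target ahead.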